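The benzenoid ring of the coumarin is built, not functionalised. It is a resorcinol-type ring with the lactone oxygen on C8a, the stereogenic side-chain carbon C1′ on C8, the ether oxygen on C7, hydrogens on C5 and C6, and C4 attached to C4a. A Danheiser benzannulation between a vinylketene (from photochemical Wolff rearrangement of an acetal-bearing diazo enone) and an enantiopure triisopropylsiloxyalkyne makes this ring with all substituents in place in one operation, forming C8a–C8, C7–C6 and C4a–C8a. The alkyne already carries the C1′ stereocentre as a silyl ether and the C2′ ketone masked as a methylene group; the acetal becomes C4.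

Key step: step 7

Remark: 3-methyl-2-methylenebutanal and 2,2-dimethoxyacetaldehyde (as its 60% aqueous solution) are treated as catalogue chemicals.
Remark: after the resolution the spatial arrangement at C1′ never changes; its CIP label alternates (S, R, S) only because the neighbouring groups change rank.

Step 1
Reactants: 1 2,2-dimethoxyacetaldehyde; 2 1-(triphenylphosphoranylidene)propan-2-one
Product: 3 (E)-5,5-dimethoxypent-3-en-2-one
Conditions: CH2Cl2/H2O, 25 °C
Reagents that add atoms: none
Why: Wittig olefination with a ketone-stabilised ylide tolerates the aqueous, non-enolisable acetal aldehyde and should give the (E)-enone.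

Step 2
Reactants: 3 (E)-5,5-dimethoxypent-3-en-2-one
Product: 5 (E)-1-diazo-5,5-dimethoxypent-3-en-2-one, via trifluoroacetyl diketone 4 (not isolated)
Conditions: LiN(SiMe3)2, THF, −78 °C; CF3CO2CH2CF3; cold dilute HCl work-up; then 4-acetamidobenzenesulfonyl azide, Et3N, H2O, MeCN, 25 °C
Reagents that add atoms: 4-acetamidobenzenesulfonyl azide, CC(=O)Nc1ccc(cc1)S(=O)(=O)N=[N+]=[N-] (the N2 unit); 2,2,2-trifluoroethyl trifluoroacetate, O=C(OCC(F)(F)F)C(F)(F)F (the trifluoroacetyl group of 4 only)
Why: Detrifluoroacetylative diazo transfer (kinetic enolisation at the methyl group, Claisen-type trifluoroacetylation, then Regitz-type transfer with loss of the trifluoroacetyl group to the sulfonamide) is the standard way to put a diazo group on the α′ carbon of an enone, and the acetal is inert to these basic conditions.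

Step 3
Reactants: 6 3-methyl-2-methylenebutanal; 7 ethynylmagnesium bromide
Product: 8 rac-5-methyl-4-methylenehex-1-yn-3-ol
Conditions: THF, 0 °C; aq. NH4Cl
Reagents that add atoms: none
Why: An alkynyl Grignard reagent adds 1,2 to the enal carbonyl; the new stereocentre forms without control and is sorted in step 4.

Step 4
Reactants: 8 rac-5-methyl-4-methylenehex-1-yn-3-ol
Product: 9 (S)-5-methyl-4-methylenehex-1-yn-3-ol
Conditions: Novozym 435 (immobilised Candida antarctica lipase B), vinyl acetate, hexane, 30 °C, stopped past half conversion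
Reagents that add atoms: none
Why: In this lipase kinetic resolution by transesterification, the empirical size rule for secondary alcohols (small ethynyl against large branched alkenyl group) predicts acetylation of the (R)-alcohol, so the wanted (S)-alcohol stays behind and its enantiomeric purity can be raised by running past half conversion.

Step 5
Reactants: 9 (S)-5-methyl-4-methylenehex-1-yn-3-ol
Product: 10 (S)-3-(tert-butyldimethylsilyloxy)-5-methyl-4-methylenehex-1-yne
Conditions: t-BuMe2SiCl, imidazole, DMF, 25 °C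
Reagents that add atoms: tert-butyldimethylsilyl chloride, CC(C)(C)[Si](C)(C)Cl
Why: Routine O-silylation of a secondary alcohol breaks no bond at the stereocentre, so configuration is retained.

Step 6
Reactants: 10 (S)-3-(tert-butyldimethylsilyloxy)-5-methyl-4-methylenehex-1-yne
Product: 13 (R)-3-(tert-butyldimethylsilyloxy)-5-methyl-4-methylene-1-(triisopropylsilyloxy)hex-1-yne, via lithium acetylide 11 (not isolated), via lithium ynolate 12 (not isolated)
Conditions: n-BuLi, THF, −78 °C; LiOOt-Bu (from t-BuOOH and LiN(SiMe3)2), −78 → 0 °C; i-Pr3SiOTf, −78 → 0 °C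
Reagents that add atoms: lithium tert-butyl peroxide, [Li+].[O-]OC(C)(C)C (the ynol oxygen); triisopropylsilyl trifluoromethanesulfonate, CC(C)[Si](C(C)C)(C(C)C)OS(=O)(=O)C(F)(F)F; n-butyllithium, [Li]CCCC (the lithium of 11 and 12 only)
Why: Oxidation of a lithium acetylide with lithium tert-butyl peroxide gives the ynolate, and the bulky silyl triflate traps it on oxygen, which is the established route to 1-siloxy-1-alkynes and does not involve the propargylic stereocentre.

Step 7
Reactants: 5 (E)-1-diazo-5,5-dimethoxypent-3-en-2-one; 13 (R)-3-(tert-butyldimethylsilyloxy)-5-methyl-4-methylene-1-(triisopropylsilyloxy)hex-1-yne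
Product: 18 6-(dimethoxymethyl)-2-[(1R)-1-(tert-butyldimethylsilyloxy)-3-methyl-2-methylenebutyl]-3-(triisopropylsilyloxy)phenol, via vinylketene 14 (not isolated), via alkenylcyclobutenone 15 (not isolated), via dienylketene 16 (not isolated), via cyclohexadienone 17 (not isolated)
Conditions: hν (254 nm, low-pressure Hg lamps, Vycor), ClCH2CH2Cl, 25 °C, 5 (1.5 equiv) added in portions; then 80 °C in the dark
Reagents that add atoms: none
Why: Light expels N2 from 5 and the Wolff shift of the alkenyl group gives vinylketene 14, the siloxyalkyne adds across the ketene C=C bond in a [2+2] cycloaddition to give cyclobutenone 15, which opens in a 4π electrocyclic step to dienylketene 16, and 16 closes to dienone 17, which enolises to phenol 18. The closest known reaction type is this very one, the Danheiser benzannulation in its photochemical Wolff mode, in which α-diazo enones and triisopropylsiloxyalkynes give 2-substituted resorcinol monosilyl ethers. The only ring that remains, the benzenoid ring, is closed by a thermally allowed disrotatory 6π electrocyclisation that joins the ketene carbon (C8a) to the acetal-bearing terminus (C4a), after the [2+2] event has made C8a–C8 and C7–C6. No stereocentre is created, since the sp3 centres of 15 and 17 are erased by ring opening and enolisation, and C1′ is a spectator under these neutral, metal-free conditions. The selectivity needed is regiochemical, and the polarisation of the ynol ether secures it: its nucleophilic carbon, the one carrying the side chain, bonds to the electrophilic ketene carbon, which places the side chain between the phenolic and the silylated oxygen. Portionwise addition of 5 keeps the ketene concentration low and should limit ketene dimerisation and acylation of the phenol.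

Step 8
Reactants: 18 6-(dimethoxymethyl)-2-[(1R)-1-(tert-butyldimethylsilyloxy)-3-methyl-2-methylenebutyl]-3-(triisopropylsilyloxy)phenol
Product: 19 2-hydroxy-3-[(1R)-1-(tert-butyldimethylsilyloxy)-3-methyl-2-methylenebutyl]-4-(triisopropylsilyloxy)benzaldehyde
Conditions: pyridinium p-toluenesulfonate (cat.), acetone/H2O, 25 °C
Reagents that add atoms: water, O
Why: Acid-catalysed hydrolysis of an aryl dimethyl acetal through a stabilised oxocarbenium ion is much faster than cleavage or ionisation of either silyl ether, so a weak acid at room temperature should free only the aldehyde.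

Step 9
Reactants: 19 2-hydroxy-3-[(1R)-1-(tert-butyldimethylsilyloxy)-3-methyl-2-methylenebutyl]-4-(triisopropylsilyloxy)benzaldehyde; 20 (triphenylphosphoranylidene)ketene (Bestmann ylide)
Product: 22 8-[(1R)-1-(tert-butyldimethylsilyloxy)-3-methyl-2-methylenebutyl]-7-(triisopropylsilyloxy)-2H-chromen-2-one, via aryl phosphoranylideneacetate 21 (not isolated)
Conditions: toluene, 90 °C
Reagents that add atoms: none
Why: In this addition–intramolecular Wittig coumarin synthesis the phenol adds to the cumulated ylide and the resulting ester ylide olefinates the neighbouring aldehyde, which can only give the cis alkene of the pyranone ring and leaves C1′ untouched under neutral conditions.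

Step 10
Reactants: 22 8-[(1R)-1-(tert-butyldimethylsilyloxy)-3-methyl-2-methylenebutyl]-7-(triisopropylsilyloxy)-2H-chromen-2-one
Product: 24 8-[(1R)-1-(tert-butyldimethylsilyloxy)-3-methyl-2-methylenebutyl]-7-methoxy-2H-chromen-2-one, via caesium phenoxide 23 (not isolated)
Conditions: CsF, MeI, DMF, 25 °C
Reagents that add atoms: iodomethane, CI; caesium fluoride, [Cs+].[F-] (the caesium of 23 only)
Why: Fluoride cleaves the silyl ether on the phenolic oxygen (the 7-oxidocoumarin is a good leaving group) far faster than the hindered secondary alkyl silyl ether, and the phenoxide is methylated in situ in a Williamson etherification.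

Step 11
Reactants: 24 8-[(1R)-1-(tert-butyldimethylsilyloxy)-3-methyl-2-methylenebutyl]-7-methoxy-2H-chromen-2-one
Product: 26 8-[(1S)-1-(tert-butyldimethylsilyloxy)-3-methyl-2-oxobutyl]-7-methoxy-2H-chromen-2-one, via diol 25 (not isolated)
Conditions: OsO4 (cat.), NaIO4, 2,6-lutidine, dioxane/H2O, 25 °C
Reagents that add atoms: osmium tetroxide, O=[Os](=O)(=O)=O (delivers the ketone oxygen and is regenerated by sodium periodate, [Na+].[O-]I(=O)(=O)=O)
Why: In this Lemieux–Johnson oxidation the electrophilic OsO4 should prefer the isolated 1,1-disubstituted alkene over the electron-poor C3=C4 bond of the pyranone, and NaIO4 cleaves the primary–tertiary diol to the ketone while the silyl ether keeps the C1′–C2′ bond from being cleaved as well.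

Step 12
Reactants: 26 8-[(1S)-1-(tert-butyldimethylsilyloxy)-3-methyl-2-oxobutyl]-7-methoxy-2H-chromen-2-one
Product: 27 8-[(1S)-1-hydroxy-3-methyl-2-oxobutyl]-7-methoxy-2H-chromen-2-one
Conditions: HF·pyridine, pyridine, THF, 0 → 25 °C
Reagents that add atoms: none
Why: Fluoride desilylation in a buffered, weakly acidic medium avoids the basic conditions that would enolise the benzylic α-oxy ketone, so the C1′ configuration should be retained.

Step 13
Reactants: 27 8-[(1S)-1-hydroxy-3-methyl-2-oxobutyl]-7-methoxy-2H-chromen-2-one; 28 3-methylbut-2-enoic acid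
Product: 29 (1S)-1-(7-methoxy-2-oxo-2H-chromen-8-yl)-3-methyl-2-oxobutyl 3-methylbut-2-enoate
Conditions: EDC·HCl, DMAP (0.1 equiv), CH2Cl2, 0 °C
Reagents that add atoms: none
Why: Steglich esterification acylates the alcohol on oxygen without breaking the C1′–O bond, and low temperature with little DMAP is meant to suppress enolisation of the α-acyloxy ketone and deconjugation of the acyl group.

Compound list
1 | 2,2-dimethoxyacetaldehyde | COC(OC)C=O | starting material
2 | 1-(triphenylphosphoranylidene)propan-2-one | CC(=O)C=P(c1ccccc1)(c1ccccc1)c1ccccc1 | starting material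
3 | (E)-5,5-dimethoxypent-3-en-2-one | COC(OC)/C=C/C(C)=O | intermediate
4 | (E)-1,1,1-trifluoro-7,7-dimethoxyhept-5-ene-2,4-dione | COC(OC)/C=C/C(=O)CC(=O)C(F)(F)F | intermediate
5 | (E)-1-diazo-5,5-dimethoxypent-3-en-2-one | COC(OC)/C=C/C(=O)C=[N+]=[N-] | intermediate
6 | 3-methyl-2-methylenebutanal | CC(C)C(=C)C=O | starting material
7 | ethynylmagnesium bromide | C#C[Mg]Br | starting material
8 | rac-5-methyl-4-methylenehex-1-yn-3-ol | C#CC(O)C(=C)C(C)C | intermediate
9 | (S)-5-methyl-4-methylenehex-1-yn-3-ol | C#C[C@H](O)C(=C)C(C)C | intermediate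
10 | (S)-3-(tert-butyldimethylsilyloxy)-5-methyl-4-methylenehex-1-yne | C#C[C@H](O[Si](C)(C)C(C)(C)C)C(=C)C(C)C | intermediate
11 | [(3R)-3-(tert-butyldimethylsilyloxy)-5-methyl-4-methylenehex-1-yn-1-yl]lithium | [Li]C#C[C@H](O[Si](C)(C)C(C)(C)C)C(=C)C(C)C | intermediate
12 | lithium (3R)-3-(tert-butyldimethylsilyloxy)-5-methyl-4-methylenehex-1-yn-1-olate | [Li]OC#C[C@H](O[Si](C)(C)C(C)(C)C)C(=C)C(C)C | intermediate
13 | (R)-3-(tert-butyldimethylsilyloxy)-5-methyl-4-methylene-1-(triisopropylsilyloxy)hex-1-yne | CC(C)[Si](C(C)C)(C(C)C)OC#C[C@H](O[Si](C)(C)C(C)(C)C)C(=C)C(C)C | intermediate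
14 | (E)-5,5-dimethoxypenta-1,3-dien-1-one | COC(OC)/C=C/C=C=O | intermediate
15 | 2-[(1R)-1-(tert-butyldimethylsilyloxy)-3-methyl-2-methylenebutyl]-4-[(E)-3,3-dimethoxyprop-1-enyl]-3-(triisopropylsilyloxy)cyclobut-2-en-1-one (mixture at C4) | COC(OC)/C=C/C1C(=O)C([C@H](O[Si](C)(C)C(C)(C)C)C(=C)C(C)C)=C1O[Si](C(C)C)(C(C)C)C(C)C | intermediate
16 | (3E,5E)-2-[(1R)-1-(tert-butyldimethylsilyloxy)-3-methyl-2-methylenebutyl]-7,7-dimethoxy-3-(triisopropylsilyloxy)hepta-1,3,5-trien-1-one | O=C=C([C@H](O[Si](C)(C)C(C)(C)C)C(=C)C(C)C)/C(O[Si](C(C)C)(C(C)C)C(C)C)=C\C=C\C(OC)OC | intermediate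
17 | 6-(dimethoxymethyl)-2-[(1R)-1-(tert-butyldimethylsilyloxy)-3-methyl-2-methylenebutyl]-3-(triisopropylsilyloxy)cyclohexa-2,4-dien-1-one (mixture at C6) | COC(OC)C1C=CC(O[Si](C(C)C)(C(C)C)C(C)C)=C([C@H](O[Si](C)(C)C(C)(C)C)C(=C)C(C)C)C1=O | intermediate
18 | 6-(dimethoxymethyl)-2-[(1R)-1-(tert-butyldimethylsilyloxy)-3-methyl-2-methylenebutyl]-3-(triisopropylsilyloxy)phenol | COC(OC)c1ccc(O[Si](C(C)C)(C(C)C)C(C)C)c([C@H](O[Si](C)(C)C(C)(C)C)C(=C)C(C)C)c1O | intermediate
19 | 2-hydroxy-3-[(1R)-1-(tert-butyldimethylsilyloxy)-3-methyl-2-methylenebutyl]-4-(triisopropylsilyloxy)benzaldehyde | O=Cc1ccc(O[Si](C(C)C)(C(C)C)C(C)C)c([C@H](O[Si](C)(C)C(C)(C)C)C(=C)C(C)C)c1O | intermediate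
20 | (triphenylphosphoranylidene)ketene (Bestmann ylide) | O=C=C=P(c1ccccc1)(c1ccccc1)c1ccccc1 | starting material
21 | 2-formyl-6-[(1R)-1-(tert-butyldimethylsilyloxy)-3-methyl-2-methylenebutyl]-5-(triisopropylsilyloxy)phenyl (triphenylphosphoranylidene)acetate | O=Cc1ccc(O[Si](C(C)C)(C(C)C)C(C)C)c([C@H](O[Si](C)(C)C(C)(C)C)C(=C)C(C)C)c1OC(=O)C=P(c1ccccc1)(c1ccccc1)c1ccccc1 | intermediate
22 | 8-[(1R)-1-(tert-butyldimethylsilyloxy)-3-methyl-2-methylenebutyl]-7-(triisopropylsilyloxy)-2H-chromen-2-one | O=c1ccc2ccc(O[Si](C(C)C)(C(C)C)C(C)C)c([C@H](O[Si](C)(C)C(C)(C)C)C(=C)C(C)C)c2o1 | intermediate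
23 | caesium 8-[(1R)-1-(tert-butyldimethylsilyloxy)-3-methyl-2-methylenebutyl]-2-oxo-2H-chromen-7-olate | [Cs+].[O-]c1ccc2ccc(=O)oc2c1[C@H](O[Si](C)(C)C(C)(C)C)C(=C)C(C)C | intermediate
24 | 8-[(1R)-1-(tert-butyldimethylsilyloxy)-3-methyl-2-methylenebutyl]-7-methoxy-2H-chromen-2-one | COc1ccc2ccc(=O)oc2c1[C@H](O[Si](C)(C)C(C)(C)C)C(=C)C(C)C | intermediate
25 | 8-[(1S)-1-(tert-butyldimethylsilyloxy)-2-hydroxy-2-(hydroxymethyl)-3-methylbutyl]-7-methoxy-2H-chromen-2-one (mixture at C2′) | COc1ccc2ccc(=O)oc2c1[C@H](O[Si](C)(C)C(C)(C)C)C(O)(CO)C(C)C | intermediate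
26 | 8-[(1S)-1-(tert-butyldimethylsilyloxy)-3-methyl-2-oxobutyl]-7-methoxy-2H-chromen-2-one | COc1ccc2ccc(=O)oc2c1[C@H](O[Si](C)(C)C(C)(C)C)C(=O)C(C)C | intermediate
27 | 8-[(1S)-1-hydroxy-3-methyl-2-oxobutyl]-7-methoxy-2H-chromen-2-one | COc1ccc2ccc(=O)oc2c1[C@H](O)C(=O)C(C)C | intermediate
28 | 3-methylbut-2-enoic acid | CC(C)=CC(=O)O | starting material
29 | (1S)-1-(7-methoxy-2-oxo-2H-chromen-8-yl)-3-methyl-2-oxobutyl 3-methylbut-2-enoate | COc1ccc2ccc(=O)oc2c1[C@H](OC(=O)C=C(C)C)C(=O)C(C)C | target

Total step count: 13. Longest linear sequence: 11 steps (steps 3 to 13, from 6).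

Steps most likely to fail

Step 7. The cycloaddition between the short-lived vinylketene and an alkyne whose reacting carbon carries a branched, silyloxy-bearing group may be too slow, so that the ketene is lost to dimerisation or to acylation of phenol already formed. The fallback buys the benzenoid ring and attaches the side chain by carbonyl addition; it sets out from 6 and comes back at 24. 1-Methoxy-3-(methoxymethoxy)benzene is lithiated between its two oxygen substituents (n-BuLi, THF, 0 °C) and added to 6 to give rac-1-[2-methoxy-6-(methoxymethoxy)phenyl]-3-methyl-2-methylenebutan-1-ol F1. Sharpless kinetic resolution (Ti(OiPr)4, D-(−)-diisopropyl tartrate, t-BuOOH, 4 Å molecular sieves, CH2Cl2, −20 °C) should leave (R)-1-[2-methoxy-6-(methoxymethoxy)phenyl]-3-methyl-2-methylenebutan-1-ol F2. Its antipode is converted into (R)-[2-methoxy-6-(methoxymethoxy)phenyl][(2S)-2-isopropyloxiran-2-yl]methanol F3, which is discarded. Silylation of F2 (t-BuMe2SiOTf, 2,6-lutidine) gives tert-butyl{(1R)-1-[2-methoxy-6-(methoxymethoxy)phenyl]-3-methyl-2-methylenebutoxy}dimethylsilane F4. Mild removal of the methoxymethyl group (Me3SiOTf, 2,2′-bipyridyl, CH2Cl2, then water) gives 2-[(1R)-1-(tert-butyldimethylsilyloxy)-3-methyl-2-methylenebutyl]-3-methoxyphenol F5. Ortho-formylation (MgCl2, Et3N, paraformaldehyde, MeCN, reflux) gives 2-hydroxy-4-methoxy-3-[(1R)-1-(tert-butyldimethylsilyloxy)-3-methyl-2-methylenebutyl]benzaldehyde F6, which with 20 under the conditions of step 9 gives 24.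

Step 13 (with the desilylation that feeds it). The free and then the acylated benzylic α-oxy ketone may enolise under the basic acyl-transfer conditions. That would erode the C1′ configuration, shift the ketol to the isomeric aryl ketone, or move the double bond of the acyl group out of conjugation. The fallback installs the ester before the ketone exists; it sets out from 24 and comes back at 29. Bu4NF in THF removes the silyl group to give 8-[(1R)-1-hydroxy-3-methyl-2-methylenebutyl]-7-methoxy-2H-chromen-2-one F7, which has no acidic C1′–H. Esterification with 28 (EDC·HCl, DMAP, CH2Cl2) gives (1R)-1-(7-methoxy-2-oxo-2H-chromen-8-yl)-3-methyl-2-methylenebutyl 3-methylbut-2-enoate F8. Ozonolysis at −78 °C to a dye end-point (Sudan Red 7B), with Me2S work-up, is then relied on to cleave the isolated 1,1-disubstituted alkene faster than the two ester-conjugated double bonds, and gives 29 directly.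

Step 9. Addition of the hindered, hydrogen-bonded phenol to the cumulated ylide may be slower than decomposition of the ylide, and prolonged heating may ionise the ortho-hydroxybenzylic silyl ether. The fallback reverses the order of bond formation; it sets out from 19 and comes back at 22. Ethyl (triphenylphosphoranylidene)acetate first olefinates the aldehyde (toluene, 60 °C) to give ethyl (E)-3-{2-hydroxy-3-[(1R)-1-(tert-butyldimethylsilyloxy)-3-methyl-2-methylenebutyl]-4-(triisopropylsilyloxy)phenyl}prop-2-enoate F9. Irradiation at 365 nm at room temperature then isomerises the cinnamate to its Z form, which lactonises with loss of ethanol to 22.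

Further compounds
F1 | step 7 | rac-1-[2-methoxy-6-(methoxymethoxy)phenyl]-3-methyl-2-methylenebutan-1-ol | COCOc1cccc(OC)c1C(O)C(=C)C(C)C
F2 | step 7 | (R)-1-[2-methoxy-6-(methoxymethoxy)phenyl]-3-methyl-2-methylenebutan-1-ol | COCOc1cccc(OC)c1[C@H](O)C(=C)C(C)C
F3 | step 7 | (R)-[2-methoxy-6-(methoxymethoxy)phenyl][(2S)-2-isopropyloxiran-2-yl]methanol | COCOc1cccc(OC)c1[C@@H](O)[C@@]1(CO1)C(C)C
F4 | step 7 | tert-butyl{(1R)-1-[2-methoxy-6-(methoxymethoxy)phenyl]-3-methyl-2-methylenebutoxy}dimethylsilane | COCOc1cccc(OC)c1[C@H](O[Si](C)(C)C(C)(C)C)C(=C)C(C)C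
F5 | step 7 | 2-[(1R)-1-(tert-butyldimethylsilyloxy)-3-methyl-2-methylenebutyl]-3-methoxyphenol | COc1cccc(O)c1[C@H](O[Si](C)(C)C(C)(C)C)C(=C)C(C)C
F6 | step 7 | 2-hydroxy-4-methoxy-3-[(1R)-1-(tert-butyldimethylsilyloxy)-3-methyl-2-methylenebutyl]benzaldehyde | COc1ccc(C=O)c(O)c1[C@H](O[Si](C)(C)C(C)(C)C)C(=C)C(C)C
F7 | step 13 | 8-[(1R)-1-hydroxy-3-methyl-2-methylenebutyl]-7-methoxy-2H-chromen-2-one | COc1ccc2ccc(=O)oc2c1[C@H](O)C(=C)C(C)C
F8 | step 13 | (1R)-1-(7-methoxy-2-oxo-2H-chromen-8-yl)-3-methyl-2-methylenebutyl 3-methylbut-2-enoate | COc1ccc2ccc(=O)oc2c1[C@H](OC(=O)C=C(C)C)C(=C)C(C)C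
F9 | step 9 | ethyl (E)-3-{2-hydroxy-3-[(1R)-1-(tert-butyldimethylsilyloxy)-3-methyl-2-methylenebutyl]-4-(triisopropylsilyloxy)phenyl}prop-2-enoate | CCOC(=O)/C=C/c1ccc(O[Si](C(C)C)(C(C)C)C(C)C)c([C@H](O[Si](C)(C)C(C)(C)C)C(=C)C(C)C)c1O
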